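**Retrosynthetic overview**

1. The target is numbered as a decahydroazulene: C1 (side chain), C2, C3, C3a (CH3), C4, C5 (OAc), C6 (=CH2), C7, C8, C8a (H); side chain C1′–C7′. The end game starts from the C5 ketone 14: C6 methylenation, C5 reduction and Mitsunobu acetate, desilylation.
2. Key disconnection: C7–C8 and C8a–C3a are made together by an intramolecular rhodium-catalysed [5+2] cycloaddition of an alkyne-tethered 1-siloxy-1-alkenylcyclopropane (11 → 13). The five-membered ring closes first (alkyne insertion), the seven-membered ring second (reductive elimination); the cyclopropane made two steps earlier is consumed.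
3. Enabling feature: in the seven-membered ring the oxygen-bearing C5 is the central atom of the five-carbon arc C3a–C4–C5–C6–C7 (a latent alkenylcyclopropane: C3a=C4 alkene, C5/C6/C7 ring). The other two ring atoms C8–C8a are adjacent (a latent alkyne), and C8a is tied to C3a by the three-carbon bridge C1–C2–C3 of the cyclopentane.
4. The acyclic precursor is unravelled from (−)-α-bisabolol: cleavage of its cyclohexene C=C maps the ring onto C3a (with its CH3), C3, C2, C1, C8a and C8, and its two stereocentres become C1 and C2′. A Schenck ene reaction transposes the side-chain alkene; C4–C7 and the exocyclic CH2 come from olefination, Kulinkovich cyclopropanation and Mannich methylenation.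
5. C3a is set in the key step under control of C1, C8a by hydrogen-atom-transfer hydrogenation, C5 by reduction and Mitsunobu inversion.

Key step: step 8

Remark: (−)-α-bisabolol is taken as the commercial (2S,1′S) enantiomer (levomenol), whose two stereocentres have the configuration needed at C1 and C2′. "Sc" stands for the (2S,4E)-6-methyl-2,6-bis(triethylsilyloxy)hept-4-en-2-yl side chain.

**Route**

Step 1
Reactants: 1 (−)-α-bisabolol
Product: 3 (3E,6S)-2-methyl-6-[(1S)-4-methylcyclohex-3-en-1-yl]hept-3-ene-2,6-diol, via tertiary allylic hydroperoxide 2 (not isolated)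
Conditions: O2, white LED, tetraphenylporphyrin (cat.), CH2Cl2, −20 °C; then PPh3, rt
Reagents that add atoms: dioxygen O=O
Why: Schenck ene reaction of singlet oxygen, in which the acyclic trisubstituted alkene should react faster than the 1-methylcyclohexene (poorly aligned allylic C–H bonds) and abstraction of a C4′ hydrogen gives the (E)-tertiary allylic hydroperoxide that PPh3 reduces; the regioisomeric secondary hydroperoxide from methyl abstraction is the expected by-product and is removed at the diol stage, and no stereocentre is touched.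

Step 2
Reactants: 3 diol
Product: 4 bis(triethylsilyl) ether of 3
Conditions: TESOTf, 2,6-lutidine, CH2Cl2, −78 → 0 °C
Reagents that add atoms: triethylsilyl trifluoromethanesulfonate CC[Si](CC)(CC)OS(=O)(=O)C(F)(F)F
Why: Silyl triflate with a hindered base is the standard silylation of tertiary alcohols; it prevents lactol formation with the aldehyde of step 3 and leaves the side-chain alkene hindered and electron-poor for the later alkene-selective steps.

Step 3
Reactants: 4 bis-silyl ether
Product: 6 (3S)-6-oxo-3-Sc-heptanal, via secondary ozonide 5 (not isolated)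
Conditions: O3, CH2Cl2, −78 °C, Sudan Red 7B as end-point indicator; then PPh3, −78 °C → rt
Reagents that add atoms: ozone [O-][O+]=O
Why: Ozonolysis, in which electrophilic ozone should select the trisubstituted ring alkene over the 1,2-disubstituted side-chain alkene (allylic silyloxy group, fully substituted neighbours) with the dye marking the end point; the stereocentre is not α to either carbonyl and is not at risk.

Step 4
Reactants: 6 keto aldehyde
Product: 8 (5S)-5-Sc-hept-6-yn-2-one, via alkenyl nonaflate 7 (not isolated)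
Conditions: C4F9SO2F (1.05 equiv), phosphazene base P2-Et (2.2 equiv), DMF, −30 °C → rt
Reagents that add atoms: none
Why: One-pot dehydration of an enolisable aldehyde to a terminal alkyne (enol nonaflate formation, then base-induced elimination) without change in carbon count; the aldehyde should enolise much faster than the methyl ketone, so one equivalent of sulfonyl fluoride is consumed at the aldehyde only, and the stereocentre becomes a non-acidic propargylic CH.

Step 5
Reactants: 8 alkynyl ketone
Product: 9 ethyl (2E,6S)-3-methyl-6-Sc-oct-2-en-7-ynoate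
Conditions: (EtO)2P(O)CH2CO2Et, NaH, THF, 0 °C → reflux; chromatographic removal of the (Z)-isomer
Reagents that add atoms: triethyl phosphonoacetate CCOC(=O)CP(=O)(OCC)OCC
Why: Horner–Wadsworth–Emmons olefination of the methyl ketone, in which the (E)-enoate (chain trans to the ester) is expected to predominate; the alkyne C–H is not acidic enough to interfere.

Step 6
Reactants: 9 enoate
Product: 10 1-[(1E,5S)-2-methyl-5-Sc-hept-1-en-6-yn-1-yl]cyclopropan-1-ol
Conditions: EtMgBr (3.5 equiv), Ti(OiPr)4 (20 mol%), THF, 0 °C → rt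
Reagents that add atoms: ethylmagnesium bromide CC[Mg]Br
Why: Kulinkovich cyclopropanation, in which the titanacyclopropane from EtMgBr and Ti(OiPr)4 converts the ester into the 1-alkenylcyclopropanol; the β,β-disubstituted enoate resists conjugate addition and the first equivalent of Grignard reagent only deprotonates the alkyne.

Step 7
Reactants: 10 cyclopropanol
Product: 11 tert-butyldimethylsilyl ether of 10
Conditions: TBSCl, imidazole, DMF, rt
Reagents that add atoms: tert-butyldimethylsilyl chloride CC(C)(C)[Si](C)(C)Cl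
Why: Standard silylation of the tertiary cyclopropanol; the silyl ether blocks ring-opening to the ketone homoenolate and becomes the enol ether of the cycloadduct.

Step 8
Reactants: 11 alkyne-tethered 1-siloxy-1-alkenylcyclopropane
Product: 13 (1S,3aR)-3a-methyl-1-Sc-2,3,3a,4,6,7-hexahydroazulen-5(1H)-one, via silyl enol ether 12 (not isolated)
Conditions: [Rh(CO)2Cl]2 (5 mol%), ClCH2CH2Cl, 80 °C; then TBAF (1.1 equiv), AcOH, THF, −78 → 0 °C
Reagents that add atoms: none
Why: Monovalent rhodium binds the alkyne and the alkenylcyclopropane of 11, opens the strained ring at C5–C7 (both CH2 groups are equivalent, so no regiochemical question arises) to a σ,π-allyl rhodacycle, inserts the tethered alkyne into the Rh–C3a bond and closes by C7–C8 reductive elimination to enol ether 12, which TBAF/AcOH cleaves to ketone 13. The closest known reaction type is the rhodium-catalysed intramolecular [5+2] cycloaddition of alkyne-tethered vinylcyclopropanes, together with the use of 1-siloxyvinylcyclopropanes as cycloheptenone precursors. The five-membered ring closes by 5-exo-dig carbometalation across the tether C1–C2–C3 (C3a–C8a bond), the seven-membered ring by C–C reductive elimination from the eight-membered rhodacycle (C7–C8 bond). The only new stereocentre, quaternary C3a, is controlled by C1: rhodium and the allyl arm C4–C5(OTBS) occupy one face of the forming cyclopentene, so the bulky C1 substituent should take the other face and end cis to the C3a methyl (3aR), while C8a stays sp2 and is set in step 9. The step needs chemoselectivity for the alkyne over the side-chain alkene (hindered, 1,2-disubstituted, allylic silyloxy, no favourable tether), the (E)-geometry of 11 to hold the tether anti to the cyclopropane, and enol ether regiocontrol, which the siloxy group fixes as C4=C5 so that the ketone appears at C5.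

Step 9
Reactants: 13 bicyclic ketone
Product: 14 (1S,3aR,8aS)-3a-methyl-1-Sc-octahydroazulen-5(1H)-one
Conditions: Mn(dpm)3 (10 mol%), PhSiH3, t-BuOOH, i-PrOH, rt
Reagents that add atoms: none
Why: Mukaiyama-type hydrogen-atom-transfer hydrogenation, in which the manganese hydride gives H• to C8 of the only alkene that leads to a tertiary radical and the C8a radical should be quenched from the face opposite both the C3a methyl and the C1 side chain, setting the trans ring fusion (8aS); the hindered 1,2-disubstituted side-chain alkene and the ketone are expected to survive.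

Step 10
Reactants: 14 trans-fused ketone
Product: 16 6-[(dimethylamino)methyl] ketone (C6 epimers), via lithium enolate 15 (not isolated)
Conditions: LDA, THF, −78 °C; then CH2=NMe2+ I−, −78 °C → rt
Reagents that add atoms: N,N-dimethylmethyleneiminium iodide C=[N+](C)C.[I-]
Why: Kinetic enolisation removes a proton from C6 and not from the neopentyl-type C4 next to quaternary C3a, and the enolate is aminomethylated by Eschenmoser's salt (Mannich reaction); the new C6 centre is erased in step 11.

Step 11
Reactants: 16 Mannich base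
Product: 18 (1S,3aR,8aS)-3a-methyl-6-methylidene-1-Sc-octahydroazulen-5(1H)-one, via trimethylammonium iodide 17 (not isolated)
Conditions: MeI, Et2O, rt; then NaHCO3 (aq), CH2Cl2, rt
Reagents that add atoms: none
Why: N-Methylation and E1cB (Hofmann-type) loss of trimethylamine from the β-ammonio ketone give the α-methylene ketone under conditions too mild to move the alkene into the ring.

Step 12
Reactants: 18 α-methylene ketone
Product: 19 (1S,3aR,5R,8aS)-3a-methyl-6-methylidene-1-Sc-decahydroazulen-5-ol
Conditions: NaBH4, CeCl3·7H2O, MeOH, −78 °C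
Reagents that add atoms: none
Why: Luche 1,2-reduction, in which hydride is expected on the C5 carbonyl face opposite the syn-axial C3a methyl (1,3-relationship), giving the (5R)-alcohol with OH cis to that methyl while cerium suppresses conjugate reduction.

Step 13
Reactants: 19 (5R)-allylic alcohol
Product: 20 (1S,3aR,5S,8aS)-3a-methyl-6-methylidene-1-Sc-decahydroazulen-5-yl acetate
Conditions: PPh3, DIAD, AcOH, toluene, 0 °C → rt
Reagents that add atoms: acetic acid CC(=O)O
Why: Mitsunobu esterification with SN2 inversion at C5, the acetate entering on the face remote from the angular methyl to give the equatorial (5S)-acetate.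

Step 14
Reactants: 20 bis-silyl acetate
Product: 21 CNP0290154.1
Conditions: HF·pyridine, pyridine, THF, 0 °C → rt
Reagents that add atoms: none
Why: Buffered fluoride cleavage of the two tertiary triethylsilyl ethers, which should leave the allylic acetate, the tertiary allylic alcohol and both alkenes untouched.

**Compound list**

1 | (−)-α-bisabolol, (2S)-6-methyl-2-[(1S)-4-methylcyclohex-3-en-1-yl]hept-5-en-2-ol | CC1=CC[C@H](CC1)[C@@](C)(O)CCC=C(C)C | starting material
2 | (2S,4E)-6-hydroperoxy-6-methyl-2-[(1S)-4-methylcyclohex-3-en-1-yl]hept-4-en-2-ol | CC1=CC[C@H](CC1)[C@@](C)(O)C/C=C/C(C)(C)OO | intermediate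
3 | (3E,6S)-2-methyl-6-[(1S)-4-methylcyclohex-3-en-1-yl]hept-3-ene-2,6-diol | CC1=CC[C@H](CC1)[C@@](C)(O)C/C=C/C(C)(C)O | intermediate
4 | (3E,6S)-2-methyl-6-[(1S)-4-methylcyclohex-3-en-1-yl]-2,6-bis(triethylsilyloxy)hept-3-ene | CC1=CC[C@H](CC1)[C@@](C)(O[Si](CC)(CC)CC)C/C=C/C(C)(C)O[Si](CC)(CC)CC | intermediate
5 | secondary ozonide of 4, 1-methyl-4-Sc-7,8,9-trioxabicyclo[4.2.1]nonane (new bridgehead centres not defined) | CC12CC[C@H]([C@@](C)(O[Si](CC)(CC)CC)C/C=C/C(C)(C)O[Si](CC)(CC)CC)CC(OO1)O2 | intermediate
6 | (3S)-3-[(2S,4E)-6-methyl-2,6-bis(triethylsilyloxy)hept-4-en-2-yl]-6-oxoheptanal | CC(=O)CC[C@@H](CC=O)[C@@](C)(O[Si](CC)(CC)CC)C/C=C/C(C)(C)O[Si](CC)(CC)CC | intermediate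
7 | (3S)-3-Sc-6-oxohept-1-en-1-yl nonafluorobutane-1-sulfonate (E/Z mixture at the enol double bond) | CC(=O)CC[C@@H](C=COS(=O)(=O)C(F)(F)C(F)(F)C(F)(F)C(F)(F)F)[C@@](C)(O[Si](CC)(CC)CC)C/C=C/C(C)(C)O[Si](CC)(CC)CC | intermediate
8 | (5S)-5-[(2S,4E)-6-methyl-2,6-bis(triethylsilyloxy)hept-4-en-2-yl]hept-6-yn-2-one | CC(=O)CC[C@@H](C#C)[C@@](C)(O[Si](CC)(CC)CC)C/C=C/C(C)(C)O[Si](CC)(CC)CC | intermediate
9 | ethyl (2E,6S)-3-methyl-6-[(2S,4E)-6-methyl-2,6-bis(triethylsilyloxy)hept-4-en-2-yl]oct-2-en-7-ynoate | CCOC(=O)/C=C(\C)CC[C@@H](C#C)[C@@](C)(O[Si](CC)(CC)CC)C/C=C/C(C)(C)O[Si](CC)(CC)CC | intermediate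
10 | 1-[(1E,5S)-2-methyl-5-[(2S,4E)-6-methyl-2,6-bis(triethylsilyloxy)hept-4-en-2-yl]hept-1-en-6-yn-1-yl]cyclopropan-1-ol | OC1(/C=C(\C)CC[C@@H](C#C)[C@@](C)(O[Si](CC)(CC)CC)C/C=C/C(C)(C)O[Si](CC)(CC)CC)CC1 | intermediate
11 | tert-butyldimethylsilyl ether of 10 | CC(C)(C)[Si](C)(C)OC1(/C=C(\C)CC[C@@H](C#C)[C@@](C)(O[Si](CC)(CC)CC)C/C=C/C(C)(C)O[Si](CC)(CC)CC)CC1 | intermediate
12 | (1S,3aR)-5-(tert-butyldimethylsilyloxy)-3a-methyl-1-Sc-1,2,3,3a,6,7-hexahydroazulene (C4=C5 and C8=C8a alkenes) | CC(C)(C)[Si](C)(C)OC1=C[C@@]2(C)CC[C@H]([C@@](C)(O[Si](CC)(CC)CC)C/C=C/C(C)(C)O[Si](CC)(CC)CC)C2=CCC1 | intermediate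
13 | (1S,3aR)-3a-methyl-1-Sc-2,3,3a,4,6,7-hexahydroazulen-5(1H)-one (C8=C8a alkene) | O=C1C[C@@]2(C)CC[C@H]([C@@](C)(O[Si](CC)(CC)CC)C/C=C/C(C)(C)O[Si](CC)(CC)CC)C2=CCC1 | intermediate
14 | (1S,3aR,8aS)-3a-methyl-1-Sc-octahydroazulen-5(1H)-one (trans-fused) | O=C1C[C@@]2(C)CC[C@H]([C@@](C)(O[Si](CC)(CC)CC)C/C=C/C(C)(C)O[Si](CC)(CC)CC)[C@@H]2CCC1 | intermediate
15 | lithium C5=C6 enolate of 14 | [Li]OC1=CCC[C@H]2[C@@H]([C@@](C)(O[Si](CC)(CC)CC)C/C=C/C(C)(C)O[Si](CC)(CC)CC)CC[C@]2(C)C1 | intermediate
16 | (1S,3aR,8aS)-6-[(dimethylamino)methyl]-3a-methyl-1-Sc-octahydroazulen-5(1H)-one (C6 epimers) | CN(C)CC1CC[C@H]2[C@@H]([C@@](C)(O[Si](CC)(CC)CC)C/C=C/C(C)(C)O[Si](CC)(CC)CC)CC[C@]2(C)CC1=O | intermediate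
17 | N-methyl ammonium iodide of 16 | C[N+](C)(C)CC1CC[C@H]2[C@@H]([C@@](C)(O[Si](CC)(CC)CC)C/C=C/C(C)(C)O[Si](CC)(CC)CC)CC[C@]2(C)CC1=O.[I-] | intermediate
18 | (1S,3aR,8aS)-3a-methyl-6-methylidene-1-Sc-octahydroazulen-5(1H)-one | C=C1CC[C@H]2[C@@H]([C@@](C)(O[Si](CC)(CC)CC)C/C=C/C(C)(C)O[Si](CC)(CC)CC)CC[C@]2(C)CC1=O | intermediate
19 | (1S,3aR,5R,8aS)-3a-methyl-6-methylidene-1-Sc-decahydroazulen-5-ol | C=C1CC[C@H]2[C@@H]([C@@](C)(O[Si](CC)(CC)CC)C/C=C/C(C)(C)O[Si](CC)(CC)CC)CC[C@]2(C)C[C@H]1O | intermediate
20 | (1S,3aR,5S,8aS)-3a-methyl-6-methylidene-1-Sc-decahydroazulen-5-yl acetate | C=C1CC[C@H]2[C@@H]([C@@](C)(O[Si](CC)(CC)CC)C/C=C/C(C)(C)O[Si](CC)(CC)CC)CC[C@]2(C)C[C@@H]1OC(C)=O | intermediate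
21 | CNP0290154.1, (1S,3aR,5S,8aS)-1-[(2S,4E)-2,6-dihydroxy-6-methylhept-4-en-2-yl]-3a-methyl-6-methylidene-decahydroazulen-5-yl acetate | C=C1CC[C@H]2[C@@H]([C@@](C)(O)C/C=C/C(C)(C)O)CC[C@]2(C)C[C@@H]1OC(C)=O | target

**Summary and risks**

Total step count: 14. Longest linear sequence: 14 steps (fully linear from 1).

Steps most likely to fail:

Step 8. The trisubstituted alkenylcyclopropane may engage rhodium too slowly, so that alkyne oligomerisation or cyclopropane opening without cycloaddition takes over. The C1 centre may also discriminate poorly between the two faces at C3a. The fallback builds ketone 13 by a [4+3] route that needs no cyclopropane and sets C3a by direct steric approach. It sets out from alkynyl ketone 8. Wittig methylenation (Ph3P=CH2, THF) gives the 1,6-enyne F1. Ring-closing enyne metathesis (second-generation Grubbs catalyst, ethylene, toluene, 80 °C) gives the 2-methyl-1-vinylcyclopentene F2. Cycloaddition with the oxyallyl cation from α,α,α′,α′-tetrabromoacetone and Fe2(CO)9 (benzene, 60 °C), on the diene face anti to the C1 substituent, gives the dibromocycloheptenone F3. Zinc–copper couple with NH4Cl in MeOH removes both bromines and the route is rejoined at 13.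

Step 4. The methyl ketone may compete in enolisation and sulfonylation, the aldehyde enolate may undergo aldol condensation, or the base may isomerise the alkyne to an allene. The fallback olefinates the ketone before the alkyne is made. It sets out from keto aldehyde 6. NaBH(OAc)3 (benzene, rt) reduces only the aldehyde to the keto alcohol F4. The Horner–Wadsworth–Emmons reaction of step 5 then gives the hydroxy enoate F5. Dess–Martin periodinane gives the enoate aldehyde F6. The nonaflyl fluoride/phosphazene dehydration, now with no ketone in the molecule, rejoins the route at enoate 9.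

Step 12. Hydride delivery in the flexible seven-membered ring may show poor facial selectivity or occur from the methyl-bearing face, so that the inversion of step 13 would give the wrong C5 epimer; SN2′ displacement in step 13 is a related risk. The fallback sets C5 under reagent control and keeps it. It sets out from enone 18. Reduction with catecholborane and (R)-2-methyl-CBS-oxazaborolidine (toluene, −78 °C), with the alkenyl side of the ketone as the large group, gives the (5S)-allylic alcohol F7. Acetylation with retention (Ac2O, DMAP, pyridine) rejoins the route at acetate 20, and step 13 is not used.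

Further compounds
F1 | step 8 | (5S)-2-methyl-5-[(2S,4E)-6-methyl-2,6-bis(triethylsilyloxy)hept-4-en-2-yl]hept-1-en-6-yne | C=C(C)CC[C@@H](C#C)[C@@](C)(O[Si](CC)(CC)CC)C/C=C/C(C)(C)O[Si](CC)(CC)CC
F2 | step 8 | (5S)-1-ethenyl-2-methyl-5-[(2S,4E)-6-methyl-2,6-bis(triethylsilyloxy)hept-4-en-2-yl]cyclopent-1-ene | C=CC1=C(C)CC[C@@H]1[C@@](C)(O[Si](CC)(CC)CC)C/C=C/C(C)(C)O[Si](CC)(CC)CC
F3 | step 8 | (1S,3aR)-4,6-dibromo-3a-methyl-1-Sc-2,3,3a,4,6,7-hexahydroazulen-5(1H)-one (bromide epimers) | O=C1C(Br)[C@@]2(C)CC[C@H]([C@@](C)(O[Si](CC)(CC)CC)C/C=C/C(C)(C)O[Si](CC)(CC)CC)C2=CCC1Br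
F4 | step 4 | (5S)-7-hydroxy-5-[(2S,4E)-6-methyl-2,6-bis(triethylsilyloxy)hept-4-en-2-yl]heptan-2-one | CC(=O)CC[C@@H](CCO)[C@@](C)(O[Si](CC)(CC)CC)C/C=C/C(C)(C)O[Si](CC)(CC)CC
F5 | step 4 | ethyl (2E,6S)-8-hydroxy-3-methyl-6-[(2S,4E)-6-methyl-2,6-bis(triethylsilyloxy)hept-4-en-2-yl]oct-2-enoate | CCOC(=O)/C=C(\C)CC[C@@H](CCO)[C@@](C)(O[Si](CC)(CC)CC)C/C=C/C(C)(C)O[Si](CC)(CC)CC
F6 | step 4 | ethyl (2E,6S)-3-methyl-8-oxo-6-[(2S,4E)-6-methyl-2,6-bis(triethylsilyloxy)hept-4-en-2-yl]oct-2-enoate | CCOC(=O)/C=C(\C)CC[C@@H](CC=O)[C@@](C)(O[Si](CC)(CC)CC)C/C=C/C(C)(C)O[Si](CC)(CC)CC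
F7 | step 12 | (1S,3aR,5S,8aS)-3a-methyl-6-methylidene-1-Sc-decahydroazulen-5-ol | C=C1CC[C@H]2[C@@H]([C@@](C)(O[Si](CC)(CC)CC)C/C=C/C(C)(C)O[Si](CC)(CC)CC)CC[C@]2(C)C[C@@H]1O
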